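**Retrosynthetic overview**

1. Feature: the benzo ring C3a–C4–C5–C6–C7–C7a carries only O1 (on C7a), C3 (on C3a), the C6 hydroxyl and the C5 styryl arm, and O1–C2–C3 bridges C7a to C3a with three atoms. This is the pattern left when a 1,6-diyne tethered through O1–C2–C3 takes up an alkoxyacetylene.
2. Target 25 ⇐ BBr3 demethylation of heptamethyl ether 24 ⇐ Horner–Wadsworth–Emmons at C5 (aldehyde 22 + phosphonate 23) ⇐ phenol-directed C5 formylation of phenol 20.
3. Phenol 20 ⇐ acid removal of the C6 tert-butyl and C4 silyl groups from 18 ⇐ ruthenium-catalysed (2+2+2) of ynol ether diyne 12 with tert-butoxyacetylene 17 (bonds C3a–C7a, C4–C5, C6–C7).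
4. Diyne 12 ⇐ anti alcohol 8 (dichlorovinyl ether, then n-BuLi) ⇐ chirality-transfer propargylation of aldehyde 6 with mesylate 5 ⇐ asymmetric alkynylation of aldehyde 1 with alkyne 2. C2 and C3 are set here and carried through.
5. Ring order: the three outer aryl rings are bought; the dihydrofuran ring and then the benzo ring are both closed in step 7.

Key step: step 7

Remark: the SMILES is read as the trans-(2S,3S) isomer; atoms are numbered as in 2,3-dihydro-1-benzofuran (O1, C2, C3, C3a, C4 to C7, C7a).

**Route**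

Step 1
Reactants: 1 3,5-dimethoxybenzaldehyde; 2 trimethylsilylacetylene
Product: 4 (R)-1-(3,5-dimethoxyphenyl)-3-(trimethylsilyl)prop-2-yn-1-ol, via ethyl[(trimethylsilyl)ethynyl]zinc 3 (not isolated)
Conditions: 2 (4 equiv), Et2Zn (4 equiv), Cy2NH (5 mol%), (S)-BINOL (40 mol%), Et2O, 20 °C; Ti(OiPr)4 (50 mol%); then 1, 20 °C; aq NH4Cl
Reagents that add atoms: none
Why: Catalytic asymmetric alkynylzinc addition under BINOL–titanium control, in which the (S)-BINOLate complex should deliver the alkynyl group to the Si face of the aryl aldehyde and so set the carbinol centre as R (to be confirmed by Mosher ester analysis before going on).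

Step 2
Reactants: 4 (R)-1-(3,5-dimethoxyphenyl)-3-(trimethylsilyl)prop-2-yn-1-ol
Product: 5 (R)-1-(3,5-dimethoxyphenyl)-3-(trimethylsilyl)prop-2-yn-1-yl methanesulfonate
Conditions: MsCl, Et3N, CH2Cl2, −78 → −40 °C; cold aqueous wash; used crude at once
Reagents that add atoms: methanesulfonyl chloride, CS(=O)(=O)Cl
Why: Standard O-sulfonylation that leaves the stereocentre untouched; the two meta methoxy groups do not stabilise a benzylic cation, so the mesylate should last long enough to be used cold without purification.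

Step 3
Reactants: 5 (R)-1-(3,5-dimethoxyphenyl)-3-(trimethylsilyl)prop-2-yn-1-yl methanesulfonate; 6 3,4-dimethoxybenzaldehyde
Product: 8 (1S,2S)-1-(3,4-dimethoxyphenyl)-2-(3,5-dimethoxyphenyl)-4-(trimethylsilyl)but-3-yn-1-ol (anti isomer), via (P)-allenyl(ethyl)zinc 7 (not isolated)
Conditions: Pd(OAc)2 (5 mol%), PPh3 (5 mol%), Et2Zn (3 equiv), THF, −78 → −20 °C; aq NH4Cl
Reagents that add atoms: none
Why: Marshall–Tamaru propargylation, in which zerovalent palladium displaces the mesylate in anti SN2' fashion, transmetallation to zinc gives allenylzinc 7 with retention, and SE2' addition to the aldehyde through a cyclic transition state transfers the axial chirality to C2 (S) and sets C1 (S) anti to it, the silyl group on the zinc-bearing carbon suppressing the allenyl carbinol pathway.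

Step 4
Reactants: 8 (1S,2S)-1-(3,4-dimethoxyphenyl)-2-(3,5-dimethoxyphenyl)-4-(trimethylsilyl)but-3-yn-1-ol
Product: 9 (E)-1,2-dichlorovinyl (1S,2S)-1-(3,4-dimethoxyphenyl)-2-(3,5-dimethoxyphenyl)-4-(trimethylsilyl)but-3-yn-1-yl ether
Conditions: KH (1.5 equiv), THF, 0 °C, 15 min; Cl2C=CHCl (1.2 equiv), −50 → 20 °C
Reagents that add atoms: trichloroethylene, ClC=C(Cl)Cl
Why: Anti addition of the potassium alkoxide to dichloroacetylene generated in the flask from trichloroethylene, the standard entry to alkynyl ethers of secondary alcohols; the alkoxide is formed cold and trapped at once, and neither stereocentre is involved.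

Step 5
Reactants: 9 (E)-1,2-dichlorovinyl ether of alcohol 8
Product: 12 (1S,2S)-1-(3,4-dimethoxyphenyl)-2-(3,5-dimethoxyphenyl)-4-(trimethylsilyl)but-3-yn-1-yl ethynyl ether, via chloroethynyl ether 10 (not isolated), via lithium alkynyl ether 11 (not isolated)
Conditions: n-BuLi (2.1 equiv), Et2O, −78 °C; MeOH, −78 °C; cold aqueous wash; concentrated below 0 °C and used at once
Reagents that add atoms: none
Why: Dehydrochlorination followed by chlorine–lithium exchange and protonation at −78 °C, in which the vinyl proton is far more acidic than the hindered C3–H and the silyl-capped alkyne has no acidic hydrogen; the stereocentres are untouched and the ether is kept cold because benzylic alkynyl ethers rearrange or lose ketene on warming.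

Step 6
Reactants: 13 potassium tert-butoxide
Product: 17 tert-butoxyacetylene, via tert-butyl (E)-1,2-dichlorovinyl ether 14 (not isolated), via tert-butyl chloroethynyl ether 15 (not isolated), via lithium tert-butoxyacetylide 16 (not isolated)
Conditions: Cl2C=CHCl (1.05 equiv), Et2O, −78 → 20 °C; n-BuLi (2.1 equiv), −78 °C; MeOH; fractionated cold under reduced pressure; kept at −20 °C
Reagents that add atoms: trichloroethylene, ClC=C(Cl)Cl
Why: The same alkoxide addition to dichloroacetylene and n-BuLi elimination–exchange sequence as in steps 4 and 5, run in one pot on an achiral alkoxide and kept below ambient temperature because the product loses isobutene on warming.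

Step 7
Reactants: 12 ynol ether diyne; 17 tert-butoxyacetylene
Product: 18 (2S,3S)-6-tert-butoxy-2-(3,4-dimethoxyphenyl)-3-(3,5-dimethoxyphenyl)-4-(trimethylsilyl)-2,3-dihydro-1-benzofuran (trans)
Conditions: Cp*RuCl(cod) (10 mol%), 17 (4 equiv), ClCH2CH2Cl, 0 → 20 °C, 12 added over 2 h
Reagents that add atoms: none
Why: Proposed new method: the Cp*RuCl fragment should couple the two tethered alkynes of 12 oxidatively into a bicyclic ruthenacycle, which forms the C3a–C7a bond and thereby closes the dihydrofuran ring as the five-membered ring fused to the metallacycle; 17 then inserts and reductive elimination forms C4–C5 and C6–C7, closing the benzo ring in a formal (2+2+2) cycloaddition driven by aromatisation. The closest known reactions are Cp*RuCl(cod)-catalysed cyclotrimerisations of 1,6-diynes with terminal alkynes and the RhCl(PPh3)3-catalysed variants of ynamide-tethered diynes that give indolines; an alkyl ynol ether tether combined with an alkoxyacetylene partner has not been shown. No stereocentre is formed, and C2 and C3 sit on the tether untouched, so the anti diyne maps onto the trans ring. The step needs the tert-butoxy group at C6 and not at C5: the bulky silyl group on the C4 terminus should make the monoalkyne enter at the unhindered C7 terminus with its substituted carbon bonded to C7, the meta orientation this catalyst shows with diynes capped at one end. It also needs cross-coupling to win over homotrimerisation of 17 and both thermally fragile ynol ethers to survive, which slow addition of 12 to excess 17 and a temperature of 0 to 20 °C should secure.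

Step 8
Reactants: 18 (2S,3S)-6-tert-butoxy-4-silyl dihydrobenzofuran
Product: 20 (2S,3S)-2-(3,4-dimethoxyphenyl)-3-(3,5-dimethoxyphenyl)-2,3-dihydro-1-benzofuran-6-ol, via 4-silyl phenol 19 (not isolated)
Conditions: TFA/CH2Cl2 1:9, 0 °C, 30 min, N2 sweep; evaporated cold; then neat TFA, 20 °C, until the silyl group is gone
Reagents that add atoms: none
Why: Acidolysis in two stages: the aryl tert-butyl ether cleaves fast through the tert-butyl cation, and the aryl–silicon bond then undergoes ipso protodesilylation through a β-silyl-stabilised arenium ion; this second stage is slow because C4 is meta to both ring oxygens and so needs neat acid, while any reversible opening of the O1–C2 bond returns the more stable trans ring because C3 is not affected.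

Step 9
Reactants: 20 (2S,3S)-2-(3,4-dimethoxyphenyl)-3-(3,5-dimethoxyphenyl)-2,3-dihydro-1-benzofuran-6-ol
Product: 21 (2S,3S)-2-(3,4-dimethoxyphenyl)-3-(3,5-dimethoxyphenyl)-6-hydroxy-2,3-dihydro-1-benzofuran-5-carbaldehyde
Conditions: MgCl2 (3 equiv), Et3N (6 equiv), (CH2O)n (10 equiv), MeCN, 75 °C; 1 M HCl
Reagents that add atoms: paraformaldehyde (as formaldehyde), C=O
Why: Casnati–Skattebøl ortho-formylation, in which the magnesium phenoxide delivers formaldehyde only to a carbon ortho to the free hydroxyl and a second formaldehyde accepts hydride; of the two ortho sites C5 (para to O1, flanked by C4–H) should win over C7 (between two oxygens), and the methoxylated rings, having no free phenol, are not touched.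

Step 10
Reactants: 21 6-hydroxy-5-carbaldehyde
Product: 22 (2S,3S)-2-(3,4-dimethoxyphenyl)-3-(3,5-dimethoxyphenyl)-6-methoxy-2,3-dihydro-1-benzofuran-5-carbaldehyde
Conditions: MeI, K2CO3, DMF, 40 °C
Reagents that add atoms: iodomethane, CI
Why: Williamson methylation of the phenol, so that the olefination meets a neutral aldehyde and not an unreactive phenoxide-conjugated one; the added methyl group leaves with the others in the last step.

Step 11
Reactants: 22 6-methoxy-5-carbaldehyde; 23 diethyl (3,5-dimethoxybenzyl)phosphonate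
Product: 24 (2S,3S)-2-(3,4-dimethoxyphenyl)-3-(3,5-dimethoxyphenyl)-5-[(E)-2-(3,5-dimethoxyphenyl)ethenyl]-6-methoxy-2,3-dihydro-1-benzofuran
Conditions: KOtBu (1.3 equiv), THF, 0 → 20 °C
Reagents that add atoms: none
Why: Horner–Wadsworth–Emmons olefination with a benzylic phosphonate anion, which gives the E stilbene; the base is too weak to remove C3–H, so the ring and both stereocentres should be unaffected.

Step 12
Reactants: 24 heptamethyl ether
Product: 25 (2S,3S)-2-(3,4-dihydroxyphenyl)-3-(3,5-dihydroxyphenyl)-5-[(E)-2-(3,5-dihydroxyphenyl)ethenyl]-2,3-dihydro-1-benzofuran-6-ol (CNP0263230.1)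
Conditions: BBr3 (14 equiv), CH2Cl2, −78 → 0 °C; MeOH, then H2O
Reagents that add atoms: none
Why: Lewis-acid ether cleavage, in which BBr3 binds each aryl methyl ether and bromide removes the methyl group by SN2; the C5 styryl arm has no aryl ring within reach for Friedel–Crafts closure and reversible O1–C2 opening returns the trans ring, so the configuration should hold at low temperature.

**Compound list**

1 | 3,5-dimethoxybenzaldehyde | COc1cc(C=O)cc(OC)c1 | starting material
2 | trimethylsilylacetylene | C#C[Si](C)(C)C | starting material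
3 | ethyl[(trimethylsilyl)ethynyl]zinc | CC[Zn]C#C[Si](C)(C)C | intermediate
4 | (R)-1-(3,5-dimethoxyphenyl)-3-(trimethylsilyl)prop-2-yn-1-ol | O[C@@H](C#C[Si](C)(C)C)c1cc(OC)cc(OC)c1 | intermediate
5 | (R)-1-(3,5-dimethoxyphenyl)-3-(trimethylsilyl)prop-2-yn-1-yl methanesulfonate | CS(=O)(=O)O[C@@H](C#C[Si](C)(C)C)c1cc(OC)cc(OC)c1 | intermediate
6 | 3,4-dimethoxybenzaldehyde | COc1ccc(C=O)cc1OC | starting material
7 | (P)-ethyl[3-(3,5-dimethoxyphenyl)-1-(trimethylsilyl)propa-1,2-dien-1-yl]zinc | CC[Zn]C([Si](C)(C)C)=[C@@]=C([H])c1cc(OC)cc(OC)c1 | intermediate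
8 | (1S,2S)-1-(3,4-dimethoxyphenyl)-2-(3,5-dimethoxyphenyl)-4-(trimethylsilyl)but-3-yn-1-ol (anti) | O[C@H](c1ccc(OC)c(OC)c1)[C@H](C#C[Si](C)(C)C)c1cc(OC)cc(OC)c1 | intermediate
9 | (E)-1,2-dichlorovinyl (1S,2S)-1-(3,4-dimethoxyphenyl)-2-(3,5-dimethoxyphenyl)-4-(trimethylsilyl)but-3-yn-1-yl ether | Cl/C=C(Cl)\O[C@H](c1ccc(OC)c(OC)c1)[C@H](C#C[Si](C)(C)C)c1cc(OC)cc(OC)c1 | intermediate
10 | chloroethynyl (1S,2S)-1-(3,4-dimethoxyphenyl)-2-(3,5-dimethoxyphenyl)-4-(trimethylsilyl)but-3-yn-1-yl ether | ClC#CO[C@H](c1ccc(OC)c(OC)c1)[C@H](C#C[Si](C)(C)C)c1cc(OC)cc(OC)c1 | intermediate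
11 | lithium 2-{[(1S,2S)-1-(3,4-dimethoxyphenyl)-2-(3,5-dimethoxyphenyl)-4-(trimethylsilyl)but-3-yn-1-yl]oxy}ethynide | [Li]C#CO[C@H](c1ccc(OC)c(OC)c1)[C@H](C#C[Si](C)(C)C)c1cc(OC)cc(OC)c1 | intermediate
12 | (1S,2S)-1-(3,4-dimethoxyphenyl)-2-(3,5-dimethoxyphenyl)-4-(trimethylsilyl)but-3-yn-1-yl ethynyl ether | C#CO[C@H](c1ccc(OC)c(OC)c1)[C@H](C#C[Si](C)(C)C)c1cc(OC)cc(OC)c1 | intermediate
13 | potassium tert-butoxide | CC(C)(C)[O-].[K+] | starting material
14 | tert-butyl (E)-1,2-dichlorovinyl ether | Cl/C=C(Cl)\OC(C)(C)C | intermediate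
15 | tert-butyl chloroethynyl ether | ClC#COC(C)(C)C | intermediate
16 | lithium tert-butoxyacetylide | [Li]C#COC(C)(C)C | intermediate
17 | tert-butoxyacetylene | C#COC(C)(C)C | intermediate
18 | (2S,3S)-6-tert-butoxy-2-(3,4-dimethoxyphenyl)-3-(3,5-dimethoxyphenyl)-4-(trimethylsilyl)-2,3-dihydro-1-benzofuran | CC(C)(C)Oc1cc([Si](C)(C)C)c2c(c1)O[C@H](c1ccc(OC)c(OC)c1)[C@H]2c1cc(OC)cc(OC)c1 | intermediate
19 | (2S,3S)-2-(3,4-dimethoxyphenyl)-3-(3,5-dimethoxyphenyl)-4-(trimethylsilyl)-2,3-dihydro-1-benzofuran-6-ol | Oc1cc([Si](C)(C)C)c2c(c1)O[C@H](c1ccc(OC)c(OC)c1)[C@H]2c1cc(OC)cc(OC)c1 | intermediate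
20 | (2S,3S)-2-(3,4-dimethoxyphenyl)-3-(3,5-dimethoxyphenyl)-2,3-dihydro-1-benzofuran-6-ol | Oc1ccc2c(c1)O[C@H](c1ccc(OC)c(OC)c1)[C@H]2c1cc(OC)cc(OC)c1 | intermediate
21 | (2S,3S)-2-(3,4-dimethoxyphenyl)-3-(3,5-dimethoxyphenyl)-6-hydroxy-2,3-dihydro-1-benzofuran-5-carbaldehyde | O=Cc1cc2c(cc1O)O[C@H](c1ccc(OC)c(OC)c1)[C@H]2c1cc(OC)cc(OC)c1 | intermediate
22 | (2S,3S)-2-(3,4-dimethoxyphenyl)-3-(3,5-dimethoxyphenyl)-6-methoxy-2,3-dihydro-1-benzofuran-5-carbaldehyde | O=Cc1cc2c(cc1OC)O[C@H](c1ccc(OC)c(OC)c1)[C@H]2c1cc(OC)cc(OC)c1 | intermediate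
23 | diethyl (3,5-dimethoxybenzyl)phosphonate | CCOP(=O)(Cc1cc(OC)cc(OC)c1)OCC | starting material
24 | (2S,3S)-2-(3,4-dimethoxyphenyl)-3-(3,5-dimethoxyphenyl)-5-[(E)-2-(3,5-dimethoxyphenyl)ethenyl]-6-methoxy-2,3-dihydro-1-benzofuran | COc1cc(OC)cc(/C=C/c2cc3c(cc2OC)O[C@H](c2ccc(OC)c(OC)c2)[C@H]3c2cc(OC)cc(OC)c2)c1 | intermediate
25 | (2S,3S)-2-(3,4-dihydroxyphenyl)-3-(3,5-dihydroxyphenyl)-5-[(E)-2-(3,5-dihydroxyphenyl)ethenyl]-2,3-dihydro-1-benzofuran-6-ol | Oc1cc(O)cc(/C=C/c2cc3c(cc2O)O[C@H](c2ccc(O)c(O)c2)[C@H]3c2cc(O)cc(O)c2)c1 | target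

**Step count**

Total steps: 12.
Longest linear sequence: 11 steps (steps 1 to 5 and 7 to 12, from aldehyde 1); step 6 is a one-step side branch.

**Steps most likely to fail**

1. Step 7 (Proposed new method).
What may go wrong: the electron-rich terminal ynol ether may divert the ruthenium catalyst into vinylidene formation or oligomerisation. Diyne 12 may lose ketene by a retro-ene path or rearrange before it cyclises. Alkyne 17 may also insert with the opposite orientation.
Fallback (known chemistry, rhodium-carbene C–H insertion): it sets out from aldehyde 1 and comes back to the route at phenol 20. Aldehyde 1 is oxidised (NaClO2, NaH2PO4, 2-methyl-2-butene) to 3,5-dimethoxybenzoic acid F1. Friedel–Crafts acylation of resorcinol with F1 (BF3·OEt2, 90 °C) should give (2,4-dihydroxyphenyl)(3,5-dimethoxyphenyl)methanone F2. The non-chelated 4-hydroxyl is protected (MOMCl, K2CO3, acetone) to give the 4-methoxymethyl ether F3. The chelated 2-hydroxyl is then alkylated with 3,4-dimethoxybenzyl chloride (K2CO3, DMF, 60 °C) to give the benzyl ether F4. Hydrazine hydrate (EtOH, AcOH cat., reflux) converts F4 into the hydrazone F5. MnO2 oxidises F5 to the diaryldiazomethane F6, which is not isolated. Rh2(S-PTAD)4 (1 mol%, CH2Cl2, 0 °C; or its enantiomer, whichever sets C3 as S) should insert the carbene into the benzylic C–H bond of the ether to give the cis-dihydrobenzofuran F7, with C3 set by the catalyst. HCl in MeOH then removes the methoxymethyl group and epimerises C2 through the ring-opened benzylic cation to the trans isomer, which is phenol 20.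

2. Step 4.
What may go wrong: the potassium alkoxide of 8 may transfer the alkynyl silyl group to oxygen, isomerise the propargylic C–H to an allene, or fragment by retro-propargylation before it is trapped by dichloroacetylene.
Fallback (no alkoxide; dichloro-olefination of a formate): it sets out from alcohol 8 and comes back at diyne 12. Alcohol 8 is formylated (formic acetic anhydride, pyridine, 0 °C) to the formate F8. PPh3/CCl4 (THF, 60 °C) should convert the formyl C=O into the 2,2-dichlorovinyl ether F9. n-BuLi (2.1 equiv, Et2O, −78 °C) and then MeOH should give 12 through the same lithium alkynyl ether 11.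

3. Step 3.
What may go wrong: the benzylic mesylate may ionise, or the aryl-substituted allenylpalladium and allenylzinc species may racemise before they add, which erodes enantiomeric purity. Anti selectivity with an aryl aldehyde may also be modest.
Fallback (configurationally stable allenylboronate): it sets out from alcohol 4 and comes back at alcohol 8. Alcohol 4 is converted (ClCO2Me, pyridine, CH2Cl2) into the methyl carbonate F10. Copper-catalysed anti-SN2' borylation (CuOtBu, Xantphos, B2pin2, THF) should give the (M)-allenylboronate F11, which does not racemise at ambient temperature. Heating F11 with aldehyde 6 in toluene, followed by diethanolamine work-up, should give anti alcohol 8 through the same closed SE2' transition state.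

**Further compounds**

F1 | step 7 | 3,5-dimethoxybenzoic acid | OC(=O)c1cc(OC)cc(OC)c1
F2 | step 7 | (2,4-dihydroxyphenyl)(3,5-dimethoxyphenyl)methanone | O=C(c1cc(OC)cc(OC)c1)c1ccc(O)cc1O
F3 | step 7 | (3,5-dimethoxyphenyl)[2-hydroxy-4-(methoxymethoxy)phenyl]methanone | O=C(c1cc(OC)cc(OC)c1)c1ccc(OCOC)cc1O
F4 | step 7 | {2-[(3,4-dimethoxybenzyl)oxy]-4-(methoxymethoxy)phenyl}(3,5-dimethoxyphenyl)methanone | O=C(c1cc(OC)cc(OC)c1)c1ccc(OCOC)cc1OCc1ccc(OC)c(OC)c1
F5 | step 7 | hydrazone of ketone F4 (E/Z mixture) | NN=C(c1cc(OC)cc(OC)c1)c1ccc(OCOC)cc1OCc1ccc(OC)c(OC)c1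
F6 | step 7 | diazo{2-[(3,4-dimethoxybenzyl)oxy]-4-(methoxymethoxy)phenyl}(3,5-dimethoxyphenyl)methane | [N-]=[N+]=C(c1cc(OC)cc(OC)c1)c1ccc(OCOC)cc1OCc1ccc(OC)c(OC)c1
F7 | step 7 | (2R,3S)-2-(3,4-dimethoxyphenyl)-3-(3,5-dimethoxyphenyl)-6-(methoxymethoxy)-2,3-dihydro-1-benzofuran (cis) | COCOc1ccc2c(c1)O[C@@H](c1ccc(OC)c(OC)c1)[C@H]2c1cc(OC)cc(OC)c1
F8 | step 4 | (1S,2S)-1-(3,4-dimethoxyphenyl)-2-(3,5-dimethoxyphenyl)-4-(trimethylsilyl)but-3-yn-1-yl formate | O=CO[C@H](c1ccc(OC)c(OC)c1)[C@H](C#C[Si](C)(C)C)c1cc(OC)cc(OC)c1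
F9 | step 4 | 2,2-dichlorovinyl (1S,2S)-1-(3,4-dimethoxyphenyl)-2-(3,5-dimethoxyphenyl)-4-(trimethylsilyl)but-3-yn-1-yl ether | ClC(Cl)=CO[C@H](c1ccc(OC)c(OC)c1)[C@H](C#C[Si](C)(C)C)c1cc(OC)cc(OC)c1
F10 | step 3 | (R)-1-(3,5-dimethoxyphenyl)-3-(trimethylsilyl)prop-2-yn-1-yl methyl carbonate | COC(=O)O[C@@H](C#C[Si](C)(C)C)c1cc(OC)cc(OC)c1
F11 | step 3 | (M)-2-[3-(3,5-dimethoxyphenyl)-1-(trimethylsilyl)propa-1,2-dien-1-yl]-4,4,5,5-tetramethyl-1,3,2-dioxaborolane | CC1(C)OB(OC1(C)C)C([Si](C)(C)C)=[C@@]=C([H])c1cc(OC)cc(OC)c1
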